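**Plan**

1. Numbering: oxolane O1–C2(aryl)–C3(CH2OH)–C4(aroyl)–C5H2; the target is 2S,3S,4R (2,3-cis, 3,4-trans); pin = pinacolato.
2. Retrosynthesis: mask the ketone as a dioxolane and the C3 hydroxymethyl as CH2–B(pin), then cut the ring bond C2–C3 to reach an open-chain 3,4,5-trimethoxybenzyl ether carrying an E-alkenylboronate. Further cuts are the benzylic C–O bond, the C=C bond (aldehyde olefination) and the C4–CH2O bond (aldehyde α-hydroxymethylation), back to ethyl 3,4,5-trimethoxybenzoylacetate.
3. Enabling feature: C2 is benzylic and bonded to O1, so in the open ether its C–H is the weakest and most hydridic bond. C3 carries a one-carbon arm, so it can be the inner carbon of a 5-exo acceptor whose outer carbon bears boron (the later OH).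
4. Forward: the chain is built linearly (ketal, aldehyde, C4 centre, alkenylboronate, benzyl ether); the only ring, the oxolane, closes in the radical step; C–B oxidation and ketal hydrolysis finish.
5. Stereochemistry: C4 comes from enamine catalysis (catalyst control); C3 and C2 arise in the cyclisation under substrate control from C4.

Key step: step 6

Remark: the descriptor at the C4 carbon changes along the route (S in 5, R from 7 on) only because substituent priorities change; the spatial arrangement is kept throughout.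

**Route**

Step 1
Reactants: 1 ethyl 3-oxo-3-(3,4,5-trimethoxyphenyl)propanoate
Product: 2 ethyl 2-[2-(3,4,5-trimethoxyphenyl)-1,3-dioxolan-2-yl]acetate
Conditions: HOCH2CH2OH (5 equiv), TsOH·H2O (5 mol%), PhMe, reflux, Dean–Stark
Reagents that add atoms: ethylene glycol, OCCO
Why: Acid-catalysed ketalisation of the aryl ketone as a 1,3-dioxolane, driven by azeotropic removal of water; the ester does not react and the ketal removes the carbonyl that would otherwise make the future C4 centre labile.

Step 2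
Reactants: 2 ethyl 2-[2-(3,4,5-trimethoxyphenyl)-1,3-dioxolan-2-yl]acetate
Product: 3 2-[2-(3,4,5-trimethoxyphenyl)-1,3-dioxolan-2-yl]acetaldehyde
Conditions: i-Bu2AlH (1.1 equiv), CH2Cl2, −78 °C; then aq. potassium sodium tartrate
Reagents that add atoms: none
Why: Partial reduction of the ester to the aldehyde with i-Bu2AlH, which stops at the tetrahedral aluminium hemiacetal at −78 °C (helped by chelation to a dioxolane oxygen) and releases the aldehyde only on hydrolytic work-up.

Step 3
Reactants: 3 2-[2-(3,4,5-trimethoxyphenyl)-1,3-dioxolan-2-yl]acetaldehyde; 4 formaldehyde (37% in water)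
Product: 5 (S)-3-hydroxy-2-[2-(3,4,5-trimethoxyphenyl)-1,3-dioxolan-2-yl]propanal (taken on crude)
Conditions: (R)-2-[diphenyl(trimethylsilyloxy)methyl]pyrrolidine (15 mol%), aq. HCHO (3 equiv), pH 7 phosphate buffer, PhMe, rt
Reagents that add atoms: formaldehyde (compound 4), C=O
Why: Enamine-catalysed crossed aldol reaction with formaldehyde (organocatalytic α-hydroxymethylation): formaldehyde should attack the E-enamine on the face away from the Ph2C(OSiMe3) group, which for the R catalyst sets the new centre as S, and the neutral buffer spares the ketal.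

Step 4
Reactants: 5 (S)-3-hydroxy-2-[2-(3,4,5-trimethoxyphenyl)-1,3-dioxolan-2-yl]propanal; 6 2-(dichloromethyl)-4,4,5,5-tetramethyl-1,3,2-dioxaborolane
Product: 7 (2R,3E)-2-[2-(3,4,5-trimethoxyphenyl)-1,3-dioxolan-2-yl]-4-(4,4,5,5-tetramethyl-1,3,2-dioxaborolan-2-yl)but-3-en-1-ol
Conditions: CrCl2 (8 equiv), LiI (4 equiv), 6 (2 equiv), THF, rt
Reagents that add atoms: 2-(dichloromethyl)-4,4,5,5-tetramethyl-1,3,2-dioxaborolane (compound 6), ClC(Cl)B1OC(C)(C)C(C)(C)O1
Why: Takai–Utimoto-type borylolefination: divalent chromium (CrCl2) turns the dihalomethylboronate (activated in the flask by chloride–iodide exchange with LiI) into a geminal dichromium species that adds to the aldehyde and eliminates to the E-alkenylboronate under non-basic conditions, so the free hydroxyl is tolerated and the α-centre is not touched.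

Step 5
Reactants: 7 (2R,3E)-2-[2-(3,4,5-trimethoxyphenyl)-1,3-dioxolan-2-yl]-4-(4,4,5,5-tetramethyl-1,3,2-dioxaborolan-2-yl)but-3-en-1-ol; 8 5-(bromomethyl)-1,2,3-trimethoxybenzene
Product: 9 2-[(1E,3R)-4-[(3,4,5-trimethoxyphenyl)methoxy]-3-[2-(3,4,5-trimethoxyphenyl)-1,3-dioxolan-2-yl]but-1-en-1-yl]-4,4,5,5-tetramethyl-1,3,2-dioxaborolane (the 3,4,5-trimethoxybenzyl ether of 7)
Conditions: NaH (1.2 equiv), Bu4NI (cat.), THF/DMF, 0 °C to rt
Reagents that add atoms: 5-(bromomethyl)-1,2,3-trimethoxybenzene (compound 8), COc1cc(CBr)cc(OC)c1OC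
Why: Williamson ether synthesis between the primary alkoxide and the reactive benzylic bromide; the stereocentre bears no acidic hydrogen and the trans alkene keeps the alkoxide from closing on boron.

Step 6
Reactants: 9 2-[(1E,3R)-4-[(3,4,5-trimethoxyphenyl)methoxy]-3-[2-(3,4,5-trimethoxyphenyl)-1,3-dioxolan-2-yl]but-1-en-1-yl]-4,4,5,5-tetramethyl-1,3,2-dioxaborolane
Product: 10 2-{[(2S,3R,4R)-2-(3,4,5-trimethoxyphenyl)-4-[2-(3,4,5-trimethoxyphenyl)-1,3-dioxolan-2-yl]oxolan-3-yl]methyl}-4,4,5,5-tetramethyl-1,3,2-dioxaborolane (aryl at C2 cis to the CH2B arm at C3; arm trans to the dioxolanyl group at C4)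
Conditions: (Bu4N)4[W10O32] (2 mol%), MeCN (0.02 M), 390 nm LEDs, rt, argon
Reagents that add atoms: none
Why: The photoexcited decatungstate anion removes a hydrogen atom from the ArCH2–O carbon of 9, the nucleophilic C2 radical adds to the inner alkene carbon, and the α-boryl radical takes a hydrogen atom (or an electron and a proton) back from the reduced polyoxotungstate, so the catalyst turns over with no net change in composition. The closest known reaction type is the decatungstate-photocatalysed Giese-type hydroalkylation of electron-poor alkenes by ethers, run here intramolecularly on an alkenylboronate, an acceptor established in other radical additions. The oxolane closes in the 5-exo-trig mode, which puts the radical on the boron-bearing carbon where the vacant boron orbital stabilises it, so 6-endo closure should not compete. C3 is set by substrate control from C4: in the chair-like transition state the bulky dioxolanyl group sits pseudo-equatorial and the CH2B arm ends trans to it. C2 is set in the same transition state, the aryl group on the planar radical carbon taking the outward position that leads to the 2,3-cis product usual for 1-substituted hex-5-enyl-type radicals; this is a kinetic preference, so irradiation should stop at full conversion before the C2–H of the product is abstracted again. The step needs site-selective hydrogen abstraction, which the substrate secures because the benzylic O–CH2 bond is the weakest and most hydridic, the tertiary allylic C4–H is shielded by the quaternary ketal carbon and deactivated by three β-oxygens, the other OCH2 groups are not benzylic, and the ketal leaves no C–H at the masked carbonyl carbon.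

Step 7
Reactants: 10 2-{[(2S,3R,4R)-2-(3,4,5-trimethoxyphenyl)-4-[2-(3,4,5-trimethoxyphenyl)-1,3-dioxolan-2-yl]oxolan-3-yl]methyl}-4,4,5,5-tetramethyl-1,3,2-dioxaborolane
Product: 12 [(2S,3S,4R)-2-(3,4,5-trimethoxyphenyl)-4-[2-(3,4,5-trimethoxyphenyl)-1,3-dioxolan-2-yl]oxolan-3-yl]methanol, via borate ester 11 (not isolated)
Conditions: NaBO3·4H2O (4 equiv), THF/H2O (1:1), rt
Reagents that add atoms: sodium perborate (NaBO3·4H2O), [Na+].[O-]OB=O
Why: Oxidation of the primary alkyl pinacol boronate with perborate: the peroxy oxygen adds to boron, the CH2 group migrates to oxygen (no stereocentre is involved) and the borate ester is hydrolysed in the same flask, while the mild, slightly basic medium leaves the ketal and the benzylic ring ether intact.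

Step 8
Reactants: 12 [(2S,3S,4R)-2-(3,4,5-trimethoxyphenyl)-4-[2-(3,4,5-trimethoxyphenyl)-1,3-dioxolan-2-yl]oxolan-3-yl]methanol
Product: 13 [(3R,4S,5S)-4-(hydroxymethyl)-5-(3,4,5-trimethoxyphenyl)oxolan-3-yl](3,4,5-trimethoxyphenyl)methanone (target; 2S,3S,4R in the numbering of the plan)
Conditions: 1 M HCl (aq), THF, 0 °C to rt
Reagents that add atoms: water, O
Why: Acid-catalysed hydrolysis of the aryl dioxolane to the ketone (ketal deprotection); C4 already holds the favoured trans relation to C3 so enolisation has no driving force, the trans CH2OH cannot reach the carbonyl to form a bicyclic hemiketal, and dilute acid at room temperature should not ionise the C2 benzylic ether.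

**Compound list**

1 | ethyl 3-oxo-3-(3,4,5-trimethoxyphenyl)propanoate | CCOC(=O)CC(=O)c1cc(OC)c(OC)c(OC)c1 | starting material
2 | ethyl 2-[2-(3,4,5-trimethoxyphenyl)-1,3-dioxolan-2-yl]acetate | CCOC(=O)CC1(c2cc(OC)c(OC)c(OC)c2)OCCO1 | intermediate
3 | 2-[2-(3,4,5-trimethoxyphenyl)-1,3-dioxolan-2-yl]acetaldehyde | O=CCC1(c2cc(OC)c(OC)c(OC)c2)OCCO1 | intermediate
4 | formaldehyde | C=O | starting material
5 | (S)-3-hydroxy-2-[2-(3,4,5-trimethoxyphenyl)-1,3-dioxolan-2-yl]propanal | OC[C@@H](C=O)C1(c2cc(OC)c(OC)c(OC)c2)OCCO1 | intermediate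
6 | 2-(dichloromethyl)-4,4,5,5-tetramethyl-1,3,2-dioxaborolane | ClC(Cl)B1OC(C)(C)C(C)(C)O1 | starting material
7 | (2R,3E)-2-[2-(3,4,5-trimethoxyphenyl)-1,3-dioxolan-2-yl]-4-(4,4,5,5-tetramethyl-1,3,2-dioxaborolan-2-yl)but-3-en-1-ol | OC[C@@H](/C=C/B1OC(C)(C)C(C)(C)O1)C2(c3cc(OC)c(OC)c(OC)c3)OCCO2 | intermediate
8 | 5-(bromomethyl)-1,2,3-trimethoxybenzene | COc1cc(CBr)cc(OC)c1OC | starting material
9 | 2-[(1E,3R)-4-[(3,4,5-trimethoxyphenyl)methoxy]-3-[2-(3,4,5-trimethoxyphenyl)-1,3-dioxolan-2-yl]but-1-en-1-yl]-4,4,5,5-tetramethyl-1,3,2-dioxaborolane | COc1cc(COC[C@@H](/C=C/B2OC(C)(C)C(C)(C)O2)C3(c4cc(OC)c(OC)c(OC)c4)OCCO3)cc(OC)c1OC | intermediate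
10 | 2-{[(2S,3R,4R)-2-(3,4,5-trimethoxyphenyl)-4-[2-(3,4,5-trimethoxyphenyl)-1,3-dioxolan-2-yl]oxolan-3-yl]methyl}-4,4,5,5-tetramethyl-1,3,2-dioxaborolane | O1CCOC1(c2cc(OC)c(OC)c(OC)c2)[C@H]3CO[C@H](c4cc(OC)c(OC)c(OC)c4)[C@@H]3CB5OC(C)(C)C(C)(C)O5 | intermediate
11 | 2-{[(2S,3S,4R)-2-(3,4,5-trimethoxyphenyl)-4-[2-(3,4,5-trimethoxyphenyl)-1,3-dioxolan-2-yl]oxolan-3-yl]methoxy}-4,4,5,5-tetramethyl-1,3,2-dioxaborolane | O1CCOC1(c2cc(OC)c(OC)c(OC)c2)[C@H]3CO[C@H](c4cc(OC)c(OC)c(OC)c4)[C@@H]3COB5OC(C)(C)C(C)(C)O5 | intermediate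
12 | [(2S,3S,4R)-2-(3,4,5-trimethoxyphenyl)-4-[2-(3,4,5-trimethoxyphenyl)-1,3-dioxolan-2-yl]oxolan-3-yl]methanol | O1CCOC1(c2cc(OC)c(OC)c(OC)c2)[C@H]3CO[C@H](c4cc(OC)c(OC)c(OC)c4)[C@@H]3CO | intermediate
13 | [(3R,4S,5S)-4-(hydroxymethyl)-5-(3,4,5-trimethoxyphenyl)oxolan-3-yl](3,4,5-trimethoxyphenyl)methanone | COc1cc(C(=O)[C@H]2CO[C@H](c3cc(OC)c(OC)c(OC)c3)[C@@H]2CO)cc(OC)c1OC | target

**Totals**

Total step count: 8. Longest linear sequence: 8 steps (from 1).

**Steps most likely to fail, with fallbacks**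

Step 6. Hydrogen abstraction may spread to other sites, and the stabilised benzylic radical may close slowly or reversibly. Continued irradiation may also re-abstract the C2–H of the product and let the kinetic 2,3-cis arrangement drift towards the all-trans isomer. The fallback sets out from 7 (with bromide 8 as the source of the benzyl unit) and returns at 10; it makes the same C2 radical by carbon–sulfur homolysis in a tin hydride chain instead of by hydrogen abstraction. Bromide 8 with PhSH and K2CO3 in acetone gives 1,2,3-trimethoxy-5-[(phenylsulfanyl)methyl]benzene F1. N-Chlorosuccinimide in CH2Cl2 converts it into 5-[chloro(phenylsulfanyl)methyl]-1,2,3-trimethoxybenzene F2, which is used in solution. With i-Pr2NEt, F2 alkylates alcohol 7 to the mixed O,S-acetal 2-[(1E,3R)-4-[(phenylsulfanyl)(3,4,5-trimethoxyphenyl)methoxy]-3-[2-(3,4,5-trimethoxyphenyl)-1,3-dioxolan-2-yl]but-1-en-1-yl]-4,4,5,5-tetramethyl-1,3,2-dioxaborolane F3; both epimers at the acetal carbon serve. Slow addition of Bu3SnH with azobisisobutyronitrile in benzene at 80 °C should then give 10. Tin hydride traps benzylic radicals slowly enough for the 5-exo closure to run and reduces the α-boryl radical irreversibly, so the product never meets a hydrogen-abstracting catalyst.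

Step 3. The enamine sits next to the ketal carbon and may push out a dioxolane oxygen (vinylogous ionisation). The neopentyl-type enamine may also react sluggishly, and the β-hydroxy aldehyde may lose configuration during work-up. The fallback sets out from 2 and returns at 7; it replaces enamine catalysis by enzymatic desymmetrisation of a prochiral diol.
- The lithium enolate of 2 (lithium diisopropylamide, LiN(i-Pr)2, THF, −78 °C) is acylated with ClCO2Et to diethyl 2-[2-(3,4,5-trimethoxyphenyl)-1,3-dioxolan-2-yl]propanedioate F4.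
- LiAlH4 in THF reduces F4 to 2-[2-(3,4,5-trimethoxyphenyl)-1,3-dioxolan-2-yl]propane-1,3-diol F5.
- A lipase (for example that from Pseudomonas fluorescens, chosen by screening for the required sense) with vinyl acetate should give (R)-3-hydroxy-2-[2-(3,4,5-trimethoxyphenyl)-1,3-dioxolan-2-yl]propyl acetate F6.
- Dess–Martin periodinane buffered with NaHCO3 oxidises F6 to (S)-3-oxo-2-[2-(3,4,5-trimethoxyphenyl)-1,3-dioxolan-2-yl]propyl acetate F7.
- F7 is taken at once through the chromium borylolefination of step 4 (CrCl2, LiI, 6) to (2R,3E)-2-[2-(3,4,5-trimethoxyphenyl)-1,3-dioxolan-2-yl]-4-(4,4,5,5-tetramethyl-1,3,2-dioxaborolan-2-yl)but-3-en-1-yl acetate F8.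
- K2CO3 in MeOH removes the acetate and returns 7.

Step 4. The β-hydroxy aldehyde may be tied up as hemiacetal oligomers. It may also fragment by retro-aldol loss of formaldehyde, or epimerise at the α-carbon, while the bulky chromium reagent attacks the hindered carbonyl slowly. The fallback sets out from 5 and returns at 7; the hydroxyl is capped and the alkene is made by a boron–Wittig reaction. Et3SiCl and imidazole in CH2Cl2 give (S)-3-[(triethylsilyl)oxy]-2-[2-(3,4,5-trimethoxyphenyl)-1,3-dioxolan-2-yl]propanal F9. Bis(pinacolatoboryl)methane is deprotonated with lithium 2,2,6,6-tetramethylpiperidide (LiTMP) in THF at 0 °C and treated with F9 at −78 °C. Addition and elimination of the boron–oxygen unit should give triethyl{[(2R,3E)-2-[2-(3,4,5-trimethoxyphenyl)-1,3-dioxolan-2-yl]-4-(4,4,5,5-tetramethyl-1,3,2-dioxaborolan-2-yl)but-3-en-1-yl]oxy}silane F10. Pyridinium p-toluenesulfonate in MeOH at 0 °C removes the silyl group and returns 7.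

**Further compounds**

F1 | step 6 | 1,2,3-trimethoxy-5-[(phenylsulfanyl)methyl]benzene | COc1cc(CSc2ccccc2)cc(OC)c1OC
F2 | step 6 | 5-[chloro(phenylsulfanyl)methyl]-1,2,3-trimethoxybenzene (racemic) | COc1cc(C(Cl)Sc2ccccc2)cc(OC)c1OC
F3 | step 6 | 2-[(1E,3R)-4-[(phenylsulfanyl)(3,4,5-trimethoxyphenyl)methoxy]-3-[2-(3,4,5-trimethoxyphenyl)-1,3-dioxolan-2-yl]but-1-en-1-yl]-4,4,5,5-tetramethyl-1,3,2-dioxaborolane (both epimers at the acetal carbon) | COc1cc(C(Sc2ccccc2)OC[C@@H](/C=C/B3OC(C)(C)C(C)(C)O3)C4(c5cc(OC)c(OC)c(OC)c5)OCCO4)cc(OC)c1OC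
F4 | step 3 | diethyl 2-[2-(3,4,5-trimethoxyphenyl)-1,3-dioxolan-2-yl]propanedioate | CCOC(=O)C(C(=O)OCC)C1(c2cc(OC)c(OC)c(OC)c2)OCCO1
F5 | step 3 | 2-[2-(3,4,5-trimethoxyphenyl)-1,3-dioxolan-2-yl]propane-1,3-diol | OCC(CO)C1(c2cc(OC)c(OC)c(OC)c2)OCCO1
F6 | step 3 | (R)-3-hydroxy-2-[2-(3,4,5-trimethoxyphenyl)-1,3-dioxolan-2-yl]propyl acetate | CC(=O)OC[C@@H](CO)C1(c2cc(OC)c(OC)c(OC)c2)OCCO1
F7 | step 3 | (S)-3-oxo-2-[2-(3,4,5-trimethoxyphenyl)-1,3-dioxolan-2-yl]propyl acetate | CC(=O)OC[C@@H](C=O)C1(c2cc(OC)c(OC)c(OC)c2)OCCO1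
F8 | step 3 | (2R,3E)-2-[2-(3,4,5-trimethoxyphenyl)-1,3-dioxolan-2-yl]-4-(4,4,5,5-tetramethyl-1,3,2-dioxaborolan-2-yl)but-3-en-1-yl acetate | CC(=O)OC[C@@H](/C=C/B1OC(C)(C)C(C)(C)O1)C2(c3cc(OC)c(OC)c(OC)c3)OCCO2
F9 | step 4 | (S)-3-[(triethylsilyl)oxy]-2-[2-(3,4,5-trimethoxyphenyl)-1,3-dioxolan-2-yl]propanal | CC[Si](CC)(CC)OC[C@@H](C=O)C1(c2cc(OC)c(OC)c(OC)c2)OCCO1
F10 | step 4 | triethyl{[(2R,3E)-2-[2-(3,4,5-trimethoxyphenyl)-1,3-dioxolan-2-yl]-4-(4,4,5,5-tetramethyl-1,3,2-dioxaborolan-2-yl)but-3-en-1-yl]oxy}silane | CC[Si](CC)(CC)OC[C@@H](/C=C/B1OC(C)(C)C(C)(C)O1)C2(c3cc(OC)c(OC)c(OC)c3)OCCO2
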